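**Retrosynthetic overview**
1. The target is cut at the ArCH2–pyrone bridge into arene 7, pyrone 11 and a one-carbon unit (Eschenmoser's salt); the forward step is a Mannich/elimination/methide-capture sequence.
2. Pyrone 11 is cut at its lactone C–O bond and C4–C5 back to pentan-3-one and an activated malonate. The ring is closed by acyl C–O bond formation in a proposed one-pot Mg-mediated annulation.
3. Arene 7 comes from C-prenylation of 5. Compound 5 comes from site-selective O-methylation (ArO–CH3 bond) of triol 4, which fixes which oxygen is the ether and leaves two equivalent ring CH positions.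
4. Triol 4 comes from phloroglucinol and (R)-2-methylbutanoic acid; the single stereocenter is bought and carried through.
5. Ring order: the benzene ring is purchased as phloroglucinol; the pyrone is the only ring built (step 4).

Assumption: (R)-2-methylbutanoic acid of at least 98% ee is a purchasable catalogue compound, and the target side chain is (R) as drawn in the SMILES.

**Step 1**
Reactants: 1 (R)-2-methylbutanoic acid; 2 phloroglucinol
Product: 4 (R)-2-methyl-1-(2,4,6-trihydroxyphenyl)butan-1-one, via (R)-2-methylbutanoyl chloride 3 (not isolated)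
Conditions: (COCl)2, cat. DMF, CH2Cl2, 0 °C → rt; then 2, AlCl3 (4 equiv), PhNO2/CH2Cl2, 0 °C → rt; aq. HCl
Reagents that add atoms: none
Why: Friedel–Crafts acylation of the very electron-rich, threefold-symmetric triol stops at mono-acylation because the ketone–AlCl3 complex is deactivated; no bond to the stereocenter is made or broken, and the reaction is kept at or below rt to suppress ketene/enol racemisation (ee checked by chiral HPLC).

**Step 2**
Reactants: 4 (R)-2-methyl-1-(2,4,6-trihydroxyphenyl)butan-1-one
Product: 5 (R)-1-(2,6-dihydroxy-4-methoxyphenyl)-2-methylbutan-1-one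
Conditions: Me2SO4 (1.0 equiv), K2CO3 (1.05 equiv), acetone, rt → 50 °C
Reagents that add atoms: dimethyl sulfate, COS(=O)(=O)OC
Why: Site-selective Williamson O-methylation: the 4-OH para to the acyl group is the most acidic and the only one not held in a hydrogen bond to the ketone, so one equivalent of a hard methylating agent goes there; the phenoxide also disfavours enolisation at the stereocenter.

**Step 3**
Reactants: 5 (R)-1-(2,6-dihydroxy-4-methoxyphenyl)-2-methylbutan-1-one; 6 prenyl bromide
Product: 7 (R)-1-[2,6-dihydroxy-4-methoxy-3-(3-methylbut-2-en-1-yl)phenyl]-2-methylbutan-1-one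
Conditions: 6 (1.0 equiv), 10% aq. KOH, 0 °C → rt; then 1 M HCl
Reagents that add atoms: none
Why: C-alkylation of an ambident phloroglucinol-type phenoxide (SN2 on the allylic bromide); water hydrogen-bonds the oxygens and steers attack to the ring carbon ortho to O−, and the two free ring carbons of 5 are equivalent, so only one mono-prenyl isomer can form.

**Step 4**
Reactants: 8 pentan-3-one; 9 bis(2,4,6-trichlorophenyl) malonate
Product: 11 6-ethyl-4-hydroxy-5-methyl-2H-pyran-2-one, via trichlorophenyl 4-methyl-3,5-dioxoheptanoate 10 (not isolated)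
Conditions: 8 (3 equiv), MgBr2·OEt2 (2.5 equiv), i-Pr2NEt (3 equiv), CH2Cl2, 0 °C; 9 added over 2 h, then rt → 40 °C; 1 M HCl
Reagents that add atoms: none
Why: Proposed new method: MgBr2/i-Pr2NEt soft enolisation should let the symmetric ketone be C-acylated at room temperature by the doubly activated malonate (an acidic CH2 and a pKa-6 aryloxide leaving group make acyl transfer easy). The Mg-chelated 3,5-dioxo aryl ester 10 then closes the ring by attack of the distal enol oxygen on the remaining aryl ester, forming the lactone C–O bond and expelling the second aryloxide. The closest known reactions are the thermal (200–250 °C) cyclocondensation of ketones with bis(2,4,6-trichlorophenyl) malonates, the silyl enol ether/malonyl dichloride pyrone synthesis, and Mg-mediated soft-enolisation C-acylation of ketones with activated esters; none has been run as this room-temperature one-pot annulation of a simple acyclic ketone.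

**Step 5**
Reactants: 11 6-ethyl-4-hydroxy-5-methyl-2H-pyran-2-one; 7 (R)-1-[2,6-dihydroxy-4-methoxy-3-(3-methylbut-2-en-1-yl)phenyl]-2-methylbutan-1-one
Product: 14 3-({2,4-dihydroxy-6-methoxy-3-[(2R)-2-methylbutanoyl]-5-(3-methylbut-2-en-1-yl)phenyl}methyl)-6-ethyl-4-hydroxy-5-methyl-2H-pyran-2-one, via pyrone Mannich base 12 (not isolated), via methylidene-pyrandione 13 (not isolated)
Conditions: 11 (1.3 equiv), Me2N+=CH2 I− (1.3 equiv), MeCN, rt, 1 h; then 7 (1.0 equiv), 60 °C; pH 5 buffer work-up
Reagents that add atoms: Eschenmoser's salt (N,N-dimethylmethylideneammonium iodide), C=[N+](C)C.[I-]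
Why: Mannich aminomethylation at pyrone C3, E1cB loss of dimethylamine to methide 13, then Friedel–Crafts-type conjugate addition by the single free, phenol-activated ring carbon of 7; this sequence is established for methylene-bridged phloroglucinol–pyrone heterodimers, the conditions are acid-free so the prenyl group does not cyclise, and the remote stereocenter is untouched.

**Compound list**
1 | (R)-2-methylbutanoic acid | CC[C@@H](C)C(=O)O | starting material
2 | phloroglucinol (benzene-1,3,5-triol) | Oc1cc(O)cc(O)c1 | starting material
3 | (R)-2-methylbutanoyl chloride | CC[C@@H](C)C(=O)Cl | intermediate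
4 | (R)-2-methyl-1-(2,4,6-trihydroxyphenyl)butan-1-one | CC[C@@H](C)C(=O)c1c(O)cc(O)cc1O | intermediate
5 | (R)-1-(2,6-dihydroxy-4-methoxyphenyl)-2-methylbutan-1-one | CC[C@@H](C)C(=O)c1c(O)cc(OC)cc1O | intermediate
6 | prenyl bromide (1-bromo-3-methylbut-2-ene) | CC(C)=CCBr | starting material
7 | (R)-1-[2,6-dihydroxy-4-methoxy-3-(3-methylbut-2-en-1-yl)phenyl]-2-methylbutan-1-one | CC[C@@H](C)C(=O)c1c(O)cc(OC)c(CC=C(C)C)c1O | intermediate
8 | pentan-3-one | CCC(=O)CC | starting material
9 | bis(2,4,6-trichlorophenyl) malonate | O=C(CC(=O)Oc1c(Cl)cc(Cl)cc1Cl)Oc1c(Cl)cc(Cl)cc1Cl | starting material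
10 | 2,4,6-trichlorophenyl 4-methyl-3,5-dioxoheptanoate (C4 unspecified, enolised) | CCC(=O)C(C)C(=O)CC(=O)Oc1c(Cl)cc(Cl)cc1Cl | intermediate
11 | 6-ethyl-4-hydroxy-5-methyl-2H-pyran-2-one | CCc1oc(=O)cc(O)c1C | intermediate
12 | 3-[(dimethylamino)methyl]-6-ethyl-4-hydroxy-5-methyl-2H-pyran-2-one | CCc1oc(=O)c(CN(C)C)c(O)c1C | intermediate
13 | 6-ethyl-5-methyl-3-methylidene-2H-pyran-2,4(3H)-dione | CCC1=C(C)C(=O)C(=C)C(=O)O1 | intermediate
14 | 3-({2,4-dihydroxy-6-methoxy-3-[(2R)-2-methylbutanoyl]-5-(3-methylbut-2-en-1-yl)phenyl}methyl)-6-ethyl-4-hydroxy-5-methyl-2H-pyran-2-one | CCc1oc(=O)c(Cc2c(O)c(C(=O)[C@H](C)CC)c(O)c(CC=C(C)C)c2OC)c(O)c1C | target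

**Totals**
Total step count: 5. Longest linear sequence: 4 steps (1 → 2 → 3 → 5); step 4 is a one-step side branch.

**Three steps most likely to fail**

1. Step 4 (proposed new annulation). The malonate may self-condense, or the ketone may be O-acylated, before the desired C-acylation. The fallback sets out from 8: TMSCl/NaI/Et3N in MeCN gives 3-(trimethylsilyloxy)pent-2-ene F1, and malonyl dichloride in Et2O at −78 °C → rt then gives the pyrone by the known silyl enol ether/malonyl dichloride synthesis. It comes back to the route at 11 and costs one extra step.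

2. Step 3 (C-prenylation of the mono-methyl ether). O-prenylation, bis-prenylation or low conversion of the less nucleophilic diol may dominate. The fallback sets out from 4 and makes the C–C bond before the C–O bond: prenylation of the triol with 6 and DBU in THF (0 °C → rt), established for phloroacylphenones, gives (R)-2-methyl-1-[2,4,6-trihydroxy-3-(3-methylbut-2-en-1-yl)phenyl]butan-1-one F2. Me2SO4/K2CO3 in acetone then methylates the 4-OH para to the acyl group, and the route is rejoined at 7 with no change in step count.

3. Step 5 (fragment union). Arene 7 is less nucleophilic than the triols used in the precedent, so methide 13 may instead be captured by a second pyrone to give the methylene-bis-pyrone. The fallback reverses the polarity and sets out from 7: Eschenmoser's salt in CH2Cl2 at rt aminomethylates the only free ring carbon to give the phenolic Mannich base (R)-1-[3-[(dimethylamino)methyl]-2,6-dihydroxy-4-methoxy-5-(3-methylbut-2-en-1-yl)phenyl]-2-methylbutan-1-one F3. Heating F3 with 11 in toluene at 100 °C expels dimethylamine to an ortho-quinone methide that C3 of the pyrone traps, coming back to the route at 14.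

**Further compounds**
F1 | step 4 | 3-(trimethylsilyloxy)pent-2-ene (E/Z mixture) | CC=C(CC)O[Si](C)(C)C
F2 | step 3 | (R)-2-methyl-1-[2,4,6-trihydroxy-3-(3-methylbut-2-en-1-yl)phenyl]butan-1-one | CC[C@@H](C)C(=O)c1c(O)cc(O)c(CC=C(C)C)c1O
F3 | step 5 | (R)-1-[3-[(dimethylamino)methyl]-2,6-dihydroxy-4-methoxy-5-(3-methylbut-2-en-1-yl)phenyl]-2-methylbutan-1-one | CC[C@@H](C)C(=O)c1c(O)c(CN(C)C)c(OC)c(CC=C(C)C)c1O
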